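**Retrosynthetic overview** (ring numbering: O1, C2 aryl-bearing, C3 carrying the C9H2O arm, C4 carrying the 3,4-dimethoxybenzyl group, C5 the OCH2 carbon)

1. Feature: in the only ring (tetrahydrofuran O1, C2–C5) the C3–C4 bond joins the benzyl-bearing C4 to C3, whose C9H2O arm can be a former terminal vinyl carbon, while C5 next to O1 can be held as an acetal carbon.
2. Leoligin 17 ⇒ alcohol 15 + angelic acid 16 (C9–O ester bond); 15 ⇒ 5-ethoxy acetal 12 (C5–OEt to C5–H).
3. 12 ⇒ bromoacetal 10: C3–C4 and C9–O are formed in one radical step (5-exo closure of the C4 radical onto the C3=C9 vinyl group, O2 capture at C9); this is the only ring-forming step.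
4. 10 ⇒ (S)-allylic alcohol 4 + enol ether 8 + NBS; 4 from 3,4-dimethoxybenzaldehyde and vinylmagnesium bromide with lipase resolution, 8 from 3-(3,4-dimethoxyphenyl)propan-1-ol.

Key step: step 7

Assumption: the lipase is taken to acetylate the (R)-alcohol faster (Kazlauskas model, aryl as the large group), so the recovered alcohol is (S); compounds 10–13 are carried as epimer mixtures at the acetal carbon (10 also at CHBr), and these centres disappear in steps 7 and 9.

**Route**

Step 1
Reactants: 1 3,4-dimethoxybenzaldehyde; 2 vinylmagnesium bromide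
Product: 3 rac-1-(3,4-dimethoxyphenyl)prop-2-en-1-ol
Conditions: vinylmagnesium bromide, THF, 0 °C; aq. NH4Cl
Reagents that add atoms: vinylmagnesium bromide (compound 2), C=C[Mg]Br
Why: Grignard 1,2-addition of the vinyl nucleophile to the aromatic aldehyde gives the racemic secondary allylic alcohol, with no stereocontrol sought at this stage.

Step 2
Reactants: 3 rac-1-(3,4-dimethoxyphenyl)prop-2-en-1-ol
Product: 4 (S)-1-(3,4-dimethoxyphenyl)prop-2-en-1-ol
Conditions: Amano lipase PS (Burkholderia cepacia lipase), vinyl acetate, MTBE, 30 °C, stopped just past half conversion; chromatography on Et3N-deactivated silica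
Reagents that add atoms: none
Why: Lipase-catalysed kinetic resolution by enantioselective transesterification should acetylate the (R)-alcohol (aryl large, vinyl medium) and leave the (S)-alcohol, whose carbinol carbon becomes C2 of the target, in high enantiomeric purity once conversion passes one half.

Step 3
Reactants: 5 3-(3,4-dimethoxyphenyl)propan-1-ol
Product: 6 3-(3,4-dimethoxyphenyl)propanal
Conditions: TEMPO (cat.), PhI(OAc)2, CH2Cl2, rt
Reagents that add atoms: none
Why: Nitroxide-catalysed (oxoammonium) oxidation of a primary alcohol stops at the aldehyde and should leave the dimethoxyarene untouched.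

Step 4
Reactants: 6 3-(3,4-dimethoxyphenyl)propanal
Product: 7 4-(3,3-diethoxypropyl)-1,2-dimethoxybenzene
Conditions: HC(OEt)3, EtOH, PPTS (cat.), rt
Reagents that add atoms: triethyl orthoformate, CCOC(OCC)OCC; ethanol, CCO
Why: Acid-catalysed acetalisation is driven to completion by the orthoformate acting as water scavenger.

Step 5
Reactants: 7 4-(3,3-diethoxypropyl)-1,2-dimethoxybenzene
Product: 8 4-(3-ethoxyprop-2-en-1-yl)-1,2-dimethoxybenzene (E/Z mixture)
Conditions: TMSOTf, iPr2NEt, CH2Cl2, −20 °C → rt
Reagents that add atoms: none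
Why: Gassman-type acetal elimination, in which the silyl triflate ionises the acetal to an oxocarbenium ion that the hindered amine deprotonates to the enol ether; the E/Z ratio is irrelevant because both alkene carbons become sp3 in the next step without any need for control.

Step 6
Reactants: 4 (S)-1-(3,4-dimethoxyphenyl)prop-2-en-1-ol; 8 4-(3-ethoxyprop-2-en-1-yl)-1,2-dimethoxybenzene; 9 N-bromosuccinimide
Product: 10 4-[(1S)-1-{[2-bromo-3-(3,4-dimethoxyphenyl)-1-ethoxypropyl]oxy}prop-2-en-1-yl]-1,2-dimethoxybenzene (mixed bromoacetal, diastereomers at the acetal and CHBr carbons)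
Conditions: NBS, 8 in excess, CH2Cl2, −40 → 0 °C; chromatography on Et3N-deactivated silica
Reagents that add atoms: N-bromosuccinimide (compound 9), O=C1CCC(=O)N1Br
Why: Bromoacetalisation (first stage of the Ueno–Stork sequence), in which the enol ether, the most nucleophilic alkene present, is brominated at its β-carbon and the resulting oxocarbenium ion is captured by the hydroxyl of 4, leaving the C2 stereocentre untouched.

Step 7
Reactants: 10 mixed bromoacetal
Product: 12 [(2S,3R,4R)-4-(3,4-dimethoxybenzyl)-2-(3,4-dimethoxyphenyl)-5-ethoxytetrahydrofuran-3-yl]methanol (C5 epimers), via C9 hydroperoxide 11 (not isolated)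
Conditions: Bu3SnH (2.5 equiv), dry air (slow stream), toluene, 0 °C → rt; then PPh3
Reagents that add atoms: dioxygen, O=O
Why: Bu3Sn• abstracts bromine to give the secondary C4 radical, which adds to the internal vinyl carbon C3 and closes the tetrahydrofuran ring (O1, C2–C5) through the C3–C4 bond in the 5-exo-trig mode; the primary C9 radical is then captured by O2, the peroxyl radical takes hydrogen from Bu3SnH, and hydroperoxide 11 is reduced to the alcohol by the stannane and finally by PPh3. The closest known reaction is the Ueno–Stork bromoacetal cyclisation run under aerobic tin hydride conditions (oxygenative radical cyclisation). C3 is set by C2: in the chair-like Beckwith–Houk transition state the aryl group on the allylic carbon sits pseudo-equatorial, which should place the aryl group and the new CH2O arm trans. C4 is set relative to C3 by the usual preference of a substituent on the radical carbon to end cis to the new exocyclic CH2 group, so benzyl and CH2OH should come out cis (2,3-trans, 3,4-cis), and both acetal epimers are expected to converge on this arrangement. The step needs ring closure to outrun oxygen capture of the C4 radical and needs facial control at the alkene; the first is served by the fast closure of a 3-oxa-5-hexenyl radical with substituted acetal and allylic carbons together with a low stationary O2 concentration (air, not pure oxygen), the second by the single C2 stereocentre.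

Step 8
Reactants: 12 [(2S,3R,4R)-4-(3,4-dimethoxybenzyl)-2-(3,4-dimethoxyphenyl)-5-ethoxytetrahydrofuran-3-yl]methanol (C5 epimers)
Product: 13 tert-butyl{[(2S,3R,4R)-4-(3,4-dimethoxybenzyl)-2-(3,4-dimethoxyphenyl)-5-ethoxytetrahydrofuran-3-yl]methoxy}diphenylsilane (C5 epimers)
Conditions: TBDPSCl, imidazole, DMF, rt
Reagents that add atoms: tert-butyl(chloro)diphenylsilane, CC(C)(C)[Si](Cl)(c1ccccc1)c1ccccc1
Why: Imidazole-promoted silylation of the primary alcohol masks the hydroxyl so that it cannot add to the C5 oxocarbenium ion in the next step, and the TBDPS ether is chosen for its stability to Lewis acid.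

Step 9
Reactants: 13 TBDPS ether of the 5-ethoxy acetal
Product: 14 tert-butyl{[(2S,3R,4R)-4-(3,4-dimethoxybenzyl)-2-(3,4-dimethoxyphenyl)tetrahydrofuran-3-yl]methoxy}diphenylsilane
Conditions: Et3SiH (excess), BF3·OEt2, CH2Cl2, −78 → −40 °C
Reagents that add atoms: none
Why: Ionic silane/Lewis acid reduction of a cyclic acetal, in which BF3 ionises the exocyclic ethoxy group and the five-membered oxocarbenium ion is reduced by hydride from Et3SiH faster than it can enolise, so C5 becomes CH2, both acetal epimers converge, and C2–C4 should remain untouched at low temperature.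

Step 10
Reactants: 14 TBDPS ether of the tetrahydrofuran
Product: 15 [(2S,3R,4R)-4-(3,4-dimethoxybenzyl)-2-(3,4-dimethoxyphenyl)tetrahydrofuran-3-yl]methanol
Conditions: Bu4NF, THF, rt
Reagents that add atoms: none
Why: Fluoride-induced desilylation frees the primary alcohol without touching any other group, and minor diastereomers carried from step 7 should be removable here by chromatography.

Step 11
Reactants: 15 [(2S,3R,4R)-4-(3,4-dimethoxybenzyl)-2-(3,4-dimethoxyphenyl)tetrahydrofuran-3-yl]methanol; 16 angelic acid ((2Z)-2-methylbut-2-enoic acid)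
Product: 17 leoligin, [(2S,3R,4R)-4-(3,4-dimethoxybenzyl)-2-(3,4-dimethoxyphenyl)tetrahydrofuran-3-yl]methyl (2Z)-2-methylbut-2-enoate
Conditions: PPh3, DIAD, THF, 0 °C → rt
Reagents that add atoms: angelic acid (compound 16), C/C=C(/C)C(=O)O
Why: Mitsunobu esterification activates the alcohol as its alkoxyphosphonium ion and lets angelate displace it at the non-stereogenic C9, so the acid is never turned into an acylating agent and its Z double bond should be preserved.

**Compound list**

1 | 3,4-dimethoxybenzaldehyde | COc1ccc(C=O)cc1OC | starting material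
2 | vinylmagnesium bromide | C=C[Mg]Br | starting material
3 | rac-1-(3,4-dimethoxyphenyl)prop-2-en-1-ol | C=CC(O)c1ccc(OC)c(OC)c1 | intermediate
4 | (S)-1-(3,4-dimethoxyphenyl)prop-2-en-1-ol | C=C[C@H](O)c1ccc(OC)c(OC)c1 | intermediate
5 | 3-(3,4-dimethoxyphenyl)propan-1-ol | COc1ccc(CCCO)cc1OC | starting material
6 | 3-(3,4-dimethoxyphenyl)propanal | COc1ccc(CCC=O)cc1OC | intermediate
7 | 4-(3,3-diethoxypropyl)-1,2-dimethoxybenzene | CCOC(CCc1ccc(OC)c(OC)c1)OCC | intermediate
8 | 4-(3-ethoxyprop-2-en-1-yl)-1,2-dimethoxybenzene (E/Z mixture) | CCOC=CCc1ccc(OC)c(OC)c1 | intermediate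
9 | N-bromosuccinimide | O=C1CCC(=O)N1Br | starting material
10 | 4-[(1S)-1-{[2-bromo-3-(3,4-dimethoxyphenyl)-1-ethoxypropyl]oxy}prop-2-en-1-yl]-1,2-dimethoxybenzene (diastereomers at the acetal and CHBr carbons) | C=C[C@H](OC(OCC)C(Br)Cc1ccc(OC)c(OC)c1)c1ccc(OC)c(OC)c1 | intermediate
11 | (2S,3R,4R)-4-(3,4-dimethoxybenzyl)-2-(3,4-dimethoxyphenyl)-5-ethoxy-3-(hydroperoxymethyl)tetrahydrofuran (C5 epimers, not isolated) | OOC[C@H]1[C@@H](Cc2ccc(OC)c(OC)c2)C(OCC)O[C@@H]1c1ccc(OC)c(OC)c1 | intermediate
12 | [(2S,3R,4R)-4-(3,4-dimethoxybenzyl)-2-(3,4-dimethoxyphenyl)-5-ethoxytetrahydrofuran-3-yl]methanol (C5 epimers) | OC[C@H]1[C@@H](Cc2ccc(OC)c(OC)c2)C(OCC)O[C@@H]1c1ccc(OC)c(OC)c1 | intermediate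
13 | tert-butyl{[(2S,3R,4R)-4-(3,4-dimethoxybenzyl)-2-(3,4-dimethoxyphenyl)-5-ethoxytetrahydrofuran-3-yl]methoxy}diphenylsilane (C5 epimers) | CC(C)(C)[Si](OC[C@H]1[C@@H](Cc2ccc(OC)c(OC)c2)C(OCC)O[C@@H]1c1ccc(OC)c(OC)c1)(c1ccccc1)c1ccccc1 | intermediate
14 | tert-butyl{[(2S,3R,4R)-4-(3,4-dimethoxybenzyl)-2-(3,4-dimethoxyphenyl)tetrahydrofuran-3-yl]methoxy}diphenylsilane | CC(C)(C)[Si](OC[C@H]1[C@@H](Cc2ccc(OC)c(OC)c2)CO[C@@H]1c1ccc(OC)c(OC)c1)(c1ccccc1)c1ccccc1 | intermediate
15 | [(2S,3R,4R)-4-(3,4-dimethoxybenzyl)-2-(3,4-dimethoxyphenyl)tetrahydrofuran-3-yl]methanol | OC[C@H]1[C@@H](Cc2ccc(OC)c(OC)c2)CO[C@@H]1c1ccc(OC)c(OC)c1 | intermediate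
16 | angelic acid, (2Z)-2-methylbut-2-enoic acid | C/C=C(/C)C(=O)O | starting material
17 | leoligin, [(2S,3R,4R)-4-(3,4-dimethoxybenzyl)-2-(3,4-dimethoxyphenyl)tetrahydrofuran-3-yl]methyl (2Z)-2-methylbut-2-enoate | C/C=C(/C)C(=O)OC[C@H]1[C@@H](Cc2ccc(OC)c(OC)c2)CO[C@@H]1c1ccc(OC)c(OC)c1 | target

**Step count**

Total steps: 11. Longest linear sequence: 9 steps (compound 5 to 17 through steps 3–11); the other branch (steps 1–2) joins at step 6.

**Steps most likely to fail**

Step 7. The risks are oxygen capture of the C4 radical before it cyclises, incomplete facial discrimination at C3 and C4 across the two acetal epimers, and peroxyl side reactions at the benzylic C2–H. The fallback replaces oxygen capture by iodine atom transfer and sets out from 4 and 8. N-Iodosuccinimide in CH2Cl2 at −40 °C should give the iodoacetal 4-[(1S)-1-{[3-(3,4-dimethoxyphenyl)-1-ethoxy-2-iodopropyl]oxy}prop-2-en-1-yl]-1,2-dimethoxybenzene F1. Et3B with a trace of air (or (Bu3Sn)2 under irradiation) should then trigger iodine-atom-transfer 5-exo cyclisation, with no O2 present during ring closure, to (2S,3S,4R)-4-(3,4-dimethoxybenzyl)-2-(3,4-dimethoxyphenyl)-5-ethoxy-3-(iodomethyl)tetrahydrofuran F2. Et3SiH/BF3·OEt2 at −78 °C should reduce the acetal to (2S,3S,4R)-4-(3,4-dimethoxybenzyl)-2-(3,4-dimethoxyphenyl)-3-(iodomethyl)tetrahydrofuran F3. Displacement of iodide by angelate (angelic acid 16, Cs2CO3, DMF, 50 °C) rejoins the route at the target 17.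

Step 9. The risks are Lewis-acid ionisation of the electron-rich benzylic C2–O1 bond (epimerisation at C2 or reductive ring opening), Friedel–Crafts capture of the C5 oxocarbenium ion by the neighbouring dimethoxyphenyl ring, and partial loss of the silyl ether. The fallback avoids the cation and sets out from 13. Mild aqueous acid (AcOH/THF/H2O) should hydrolyse the acetal to the lactol 4-({[tert-butyl(diphenyl)silyl]oxy}methyl)-3-(3,4-dimethoxybenzyl)-5-(3,4-dimethoxyphenyl)tetrahydrofuran-2-ol F4. NaBH4 in MeOH should reduce it through its open hydroxy-aldehyde form to 3-({[tert-butyl(diphenyl)silyl]oxy}methyl)-2-(3,4-dimethoxybenzyl)-4-(3,4-dimethoxyphenyl)butane-1,4-diol F5. Selective sulfonylation of the primary hydroxyl (TsCl, Et3N, DMAP cat., CH2Cl2, 0 °C) should give the primary 4-methylbenzenesulfonate of that diol F6. NaH in THF then closes the ring by attack of the C2 alkoxide on C5, with C2 retained because its C–O bond is never broken, and the route is rejoined at 14.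

Step 11. The risks are slow displacement at the β-branched C9 alkoxyphosphonium centre and phosphine-induced Z to E isomerisation of the product (tiglate formation). The fallback is a two-step alkylative esterification from 15. MsCl/Et3N in CH2Cl2 at 0 °C should give [(2S,3R,4R)-4-(3,4-dimethoxybenzyl)-2-(3,4-dimethoxyphenyl)tetrahydrofuran-3-yl]methyl methanesulfonate F7. Heating F7 with angelic acid 16 and Cs2CO3 in DMF (50–60 °C) lets the configurationally stable carboxylate displace the sulfonate with no phosphine and no acyl activation, rejoining the route at 17.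

**Further compounds**

F1 | step 7 | 4-[(1S)-1-{[3-(3,4-dimethoxyphenyl)-1-ethoxy-2-iodopropyl]oxy}prop-2-en-1-yl]-1,2-dimethoxybenzene (diastereomers at the acetal and CHI carbons) | C=C[C@H](OC(OCC)C(I)Cc1ccc(OC)c(OC)c1)c1ccc(OC)c(OC)c1
F2 | step 7 | (2S,3S,4R)-4-(3,4-dimethoxybenzyl)-2-(3,4-dimethoxyphenyl)-5-ethoxy-3-(iodomethyl)tetrahydrofuran (C5 epimers) | IC[C@H]1[C@@H](Cc2ccc(OC)c(OC)c2)C(OCC)O[C@@H]1c1ccc(OC)c(OC)c1
F3 | step 7 | (2S,3S,4R)-4-(3,4-dimethoxybenzyl)-2-(3,4-dimethoxyphenyl)-3-(iodomethyl)tetrahydrofuran | IC[C@H]1[C@@H](Cc2ccc(OC)c(OC)c2)CO[C@@H]1c1ccc(OC)c(OC)c1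
F4 | step 9 | 4-({[tert-butyl(diphenyl)silyl]oxy}methyl)-3-(3,4-dimethoxybenzyl)-5-(3,4-dimethoxyphenyl)tetrahydrofuran-2-ol (anomers, ring configuration as in 13) | CC(C)(C)[Si](OC[C@H]1[C@@H](Cc2ccc(OC)c(OC)c2)C(O)O[C@@H]1c1ccc(OC)c(OC)c1)(c1ccccc1)c1ccccc1
F5 | step 9 | 3-({[tert-butyl(diphenyl)silyl]oxy}methyl)-2-(3,4-dimethoxybenzyl)-4-(3,4-dimethoxyphenyl)butane-1,4-diol (configuration as in 13) | CC(C)(C)[Si](OC[C@@H]([C@@H](Cc2ccc(OC)c(OC)c2)CO)[C@H](O)c1ccc(OC)c(OC)c1)(c1ccccc1)c1ccccc1
F6 | step 9 | 3-({[tert-butyl(diphenyl)silyl]oxy}methyl)-2-(3,4-dimethoxybenzyl)-4-(3,4-dimethoxyphenyl)-4-hydroxybutyl 4-methylbenzenesulfonate | CC(C)(C)[Si](OC[C@@H]([C@@H](Cc2ccc(OC)c(OC)c2)COS(=O)(=O)c2ccc(C)cc2)[C@H](O)c1ccc(OC)c(OC)c1)(c1ccccc1)c1ccccc1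
F7 | step 11 | [(2S,3R,4R)-4-(3,4-dimethoxybenzyl)-2-(3,4-dimethoxyphenyl)tetrahydrofuran-3-yl]methyl methanesulfonate | CS(=O)(=O)OC[C@H]1[C@@H](Cc2ccc(OC)c(OC)c2)CO[C@@H]1c1ccc(OC)c(OC)c1
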